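**Retrosynthetic overview**

- Last operations: desilylation, and before it an equatorial methyl addition to the cyclohexanone of a tetracyclic diketone (sets the axial tertiary alcohol).
- Key disconnection: the linker C–C bond next to the cycloheptenone, the oxepane C–O bond and the cyclohexane C–C bond are all cut together. Forward, a hydroazulene silyl dienol ether adds to a bis-epoxy vinyl ketone (vinylogous Mukaiyama–Michael), and the enol silane so formed closes oxepane and cyclohexanone in the same flask.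
- Hydroazulene half: seven-membered ring by intramolecular Claisen condensation on a cyclopentane; its three stereocentres come from a catalytic asymmetric methyl addition and an OH-directed hydrogenation; the cyclopentane comes from cyclopentane-1,3-dione.
- Bis-epoxy vinyl ketone: from geranyl bromide by Weinreb amide alkylation, Shi epoxidation and vinyl Grignard addition.
- Ring order: cyclopentane (purchased) → cycloheptane → oxepane and cyclohexane together, last.

Assumption: a one-flask sequence counts as one step, and the antipode of each chiral catalyst is the one that gives the configuration stated at that step.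

**Route**

Step 1
Reactants: 1 cyclopentane-1,3-dione; 2 ethyl glyoxylate
Product: 4 ethyl 2-(2,5-dioxocyclopentyl)acetate, via alkylidene dione 3 (not isolated)
Conditions: Hantzsch ester (1.1 equiv), L-proline (10 mol%), CH2Cl2, rt
Reagents that add atoms: none
Why: Knoevenagel condensation followed by Hantzsch-ester transfer hydrogenation (organocatalytic reductive alkylation) gives clean C-monoalkylation of the cyclic 1,3-dione where direct alkylation would give O-alkylation; no stereocentre is formed.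

Step 2
Reactants: 4 ethyl 2-(2,5-dioxocyclopentyl)acetate
Product: 5 ethyl 2-(2-chloro-5-oxocyclopent-1-en-1-yl)acetate
Conditions: (COCl)2 (1.2 equiv), DMF (cat.), CH2Cl2, 0 °C → rt
Reagents that add atoms: oxalyl chloride O=C(Cl)C(Cl)=O
Why: Vilsmeier-type activation of the enol gives the vinylogous acid chloride; the dione is symmetric, so only one regioisomer can form.

Step 3
Reactants: 5 ethyl 2-(2-chloro-5-oxocyclopent-1-en-1-yl)acetate; 6 pentan-3-one
Product: 8 ethyl 2-[2-(2-methyl-3-oxopentan-2-yl)-5-oxocyclopent-1-en-1-yl]acetate, via monomethyl keto ester 7 (not isolated)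
Conditions: LiN(iPr)2 (2.2 equiv), 6 (2.2 equiv), THF, −78 °C; add 5, −78 → 0 °C; then MeI (3 equiv), DMPU, 0 °C → rt
Reagents that add atoms: iodomethane CI
Why: Conjugate addition–elimination of the ketone lithium enolate on the β-chloro enone (vinylogous acyl substitution) gives a vinylogous β-diketone whose acidic CH is deprotonated by the second equivalent of enolate and C-methylated, as in the second alkylation of Hagemann's ester (the enone α-carbon is already substituted), to build the quaternary carbon; no stereocentre remains.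

Step 4
Reactants: 8 ethyl 2-[2-(2-methyl-3-oxopentan-2-yl)-5-oxocyclopent-1-en-1-yl]acetate
Product: 9 ethyl 2-[(5R)-5-hydroxy-5-methyl-2-(2-methyl-3-oxopentan-2-yl)cyclopent-1-en-1-yl]acetate
Conditions: Me2Zn (3 equiv), Ti(OiPr)4 (1.2 equiv), trans-1,2-bis[(2-exo-hydroxybornan-10-yl)sulfonylamino]cyclohexane (10 mol%, antipode giving the 5R carbinol), toluene/hexanes, rt; aq. NH4Cl
Reagents that add atoms: dimethylzinc C[Zn]C
Why: Catalytic enantioselective 1,2-addition of a methyl group to a 2-substituted cycloalkenone (titanium bis(sulfonamide) diol catalyst); the α-substituent differentiates the two carbonyl faces and sets the 5R carbinol, while the ethyl ketone flanked by a quaternary carbon and the ester do not react.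

Step 5
Reactants: 9 ethyl 2-[(5R)-5-hydroxy-5-methyl-2-(2-methyl-3-oxopentan-2-yl)cyclopent-1-en-1-yl]acetate
Product: 10 ethyl 2-[(1R,2R,5R)-2-hydroxy-2-methyl-5-(2-methyl-3-oxopentan-2-yl)cyclopentyl]acetate
Conditions: H2 (50 bar), [Ir(cod)(PCy3)(py)]PF6 (10 mol%), CH2Cl2, rt
Reagents that add atoms: none
Why: Hydroxyl-directed homogeneous hydrogenation: iridium binds the tertiary OH and delivers both hydrogens to the alkene face syn to it, so the two new CH centres are cis to each other and to OH (both side chains trans to OH).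

Step 6
Reactants: 10 ethyl 2-[(1R,2R,5R)-2-hydroxy-2-methyl-5-(2-methyl-3-oxopentan-2-yl)cyclopentyl]acetate
Product: 11 (1R,3aR,8aR)-1-hydroxy-1,4,4,6-tetramethyloctahydroazulene-5,7(1H,6H)-dione
Conditions: KOtBu (3 equiv), THF, 0 °C → rt; 1 M HCl
Reagents that add atoms: none
Why: Intramolecular crossed Claisen (Dieckmann-type) condensation: the ketone can enolize only toward its CH2 (the other side is quaternary), the cis side chains and the gem-dimethyl group favour seven-membered ring closure, and deprotonation of the β-diketone drives it; existing stereocentres are not acidic and the new C6 centre is an enolizable mixture.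

Step 7
Reactants: 11 (1R,3aR,8aR)-1-hydroxy-1,4,4,6-tetramethyloctahydroazulene-5,7(1H,6H)-dione
Product: 12 (1R,3aR,8aR)-1,7-bis(tert-butyldimethylsilyloxy)-1,4,4,6-tetramethyl-2,3,3a,4,8,8a-hexahydroazulen-5(1H)-one
Conditions: TBSOTf (2.5 equiv), Et3N (4 equiv), CH2Cl2, −78 → 0 °C
Reagents that add atoms: tert-butyldimethylsilyl trifluoromethanesulfonate CC(C)(C)[Si](C)(C)OS(=O)(=O)C(F)(F)F
Why: O-silylation of the β-diketone enolate at the oxygen remote from the gem-dimethyl group (the less hindered one) and silylation of the tertiary alcohol; no stereocentre changes.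

Step 8
Reactants: 12 (1R,3aR,8aR)-1,7-bis(tert-butyldimethylsilyloxy)-1,4,4,6-tetramethyl-2,3,3a,4,8,8a-hexahydroazulen-5(1H)-one
Product: 13 (1R,3aR,8aR)-1,7-bis(tert-butyldimethylsilyloxy)-1,4,4,6-tetramethyl-5-methylidene-1,2,3,3a,4,5,8,8a-octahydroazulene
Conditions: Cp2TiMe2 (3 equiv), toluene, 70 °C, dark
Reagents that add atoms: dimethyltitanocene C[Ti](C)(C1C=CC=C1)C1C=CC=C1
Why: Petasis methylenation (titanium methylidene, non-basic) converts the hindered vinylogous ester carbonyl into the exocyclic methylene and so gives the linear silyl dienol ether as a single regioisomer, which enolization of the parent enone would not; no stereocentre changes.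

Step 9
Reactants: 14 geranyl bromide; 15 N-methoxy-N-methylacetamide
Product: 16 (4E)-N-methoxy-N,5,9-trimethyldeca-4,8-dienamide
Conditions: LiN(iPr)2 (1.1 equiv), 15, THF, −78 °C; then 14, −78 → 0 °C
Reagents that add atoms: none
Why: SN2 alkylation of the Weinreb acetamide enolate with the primary allylic bromide; the E alkene is untouched.

Step 10
Reactants: 16 (4E)-N-methoxy-N,5,9-trimethyldeca-4,8-dienamide
Product: 17 3-[(2R,3R)-3-{2-[(2R)-3,3-dimethyloxiran-2-yl]ethyl}-3-methyloxiran-2-yl]-N-methoxy-N-methylpropanamide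
Conditions: D-fructose-derived Shi ketone (0.6 equiv), KHSO5 (as 2KHSO5·KHSO4·K2SO4, 3 equiv), K2CO3, Bu4NHSO4 (cat.), MeCN/dimethoxymethane/aq. Na2B4O7 buffer (pH 10.5), 0 °C
Reagents that add atoms: potassium peroxymonosulfate [K+].[O-]S(=O)(=O)OO
Why: Shi asymmetric epoxidation (chiral dioxirane, spiro transition state) oxidizes both trisubstituted alkenes from the same enantioface; the D-fructose-derived ketone gives R at each epoxide CH carbon and R,R for the internal E-epoxide.

Step 11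
Reactants: 17 3-[(2R,3R)-3-{2-[(2R)-3,3-dimethyloxiran-2-yl]ethyl}-3-methyloxiran-2-yl]-N-methoxy-N-methylpropanamide
Product: 18 5-[(2R,3R)-3-{2-[(2R)-3,3-dimethyloxiran-2-yl]ethyl}-3-methyloxiran-2-yl]pent-1-en-3-one
Conditions: CH2=CHMgBr (1.5 equiv), THF, −20 → 0 °C; cold 1 M HCl quench
Reagents that add atoms: vinylmagnesium bromide C=C[Mg]Br
Why: Weinreb ketone synthesis: the chelated tetrahedral intermediate prevents over-addition, and trisubstituted epoxides are inert to the Grignard reagent at this temperature; stereocentres are untouched.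

Step 12
Reactants: 13 (1R,3aR,8aR)-1,7-bis(tert-butyldimethylsilyloxy)-1,4,4,6-tetramethyl-5-methylidene-1,2,3,3a,4,5,8,8a-octahydroazulene; 18 5-[(2R,3R)-3-{2-[(2R)-3,3-dimethyloxiran-2-yl]ethyl}-3-methyloxiran-2-yl]pent-1-en-3-one
Product: 20 (1R,3aR,8aR)-1-(tert-butyldimethylsilyloxy)-5-{2-[(3R,5aR,6R,9aR)-3-(tert-butyldimethylsilyloxy)-2,2,5a-trimethyl-7-oxodecahydro-1-benzoxepin-6-yl]ethyl}-1,4,4,6-tetramethyl-2,3,3a,4,8,8a-hexahydroazulen-7(1H)-one, via silyl enol ether 19 (not isolated)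
Conditions: 13 (1.2 equiv), 18, 2,6-di-tert-butyl-4-methylpyridine (0.5 equiv), CH2Cl2, −78 °C; TBSOTf (0.1 equiv), 1 h; then TBSOTf (0.3 equiv), −78 → −40 °C; aq. NaHCO3
Reagents that add atoms: none
Why: Proposed new method: a silyl-triflate-catalysed vinylogous Mukaiyama–Michael addition coupled in one flask to an epoxide-opening oxa-/carbacyclization (closest known reactions: R3SiOTf-catalysed Mukaiyama–Michael additions of silyl dienol ethers, and TMSOTf-promoted tandem cyclizations of bis-epoxides terminated by enol silanes); TBSOTf silylates the enone oxygen of 18, the unhindered exocyclic CH2 of the transoid diene 13 (α-carbon fully substituted, no s-cis geometry, so neither α-attack nor Diels–Alder competes) adds to the vinyl terminus and returns its silyl group to triflate, forming enol silane 19 regiospecifically and restoring the tetrasubstituted enone; TBSOTf then silylates the terminal epoxide, the internal epoxide oxygen opens it at the tertiary carbon, and the enol silane carbon opens the resulting epoxonium at its tertiary carbon with inversion through a chair, giving the trans-fused oxepane–cyclohexanone (5aR and 9aR from the internal epoxide, 3R carried over); the oxocarbenium releases the silyl cation, so TBSOTf is a relay catalyst, and the C6 side chain settles equatorial (6R) because that centre is epimerizable next to the ketone.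

Step 13
Reactants: 20 (1R,3aR,8aR)-1-(tert-butyldimethylsilyloxy)-5-{2-[(3R,5aR,6R,9aR)-3-(tert-butyldimethylsilyloxy)-2,2,5a-trimethyl-7-oxodecahydro-1-benzoxepin-6-yl]ethyl}-1,4,4,6-tetramethyl-2,3,3a,4,8,8a-hexahydroazulen-7(1H)-one
Product: 21 (1R,3aR,8aR)-1-(tert-butyldimethylsilyloxy)-5-{2-[(3R,5aR,6R,7S,9aR)-3-(tert-butyldimethylsilyloxy)-7-hydroxy-2,2,5a,7-tetramethyldecahydro-1-benzoxepin-6-yl]ethyl}-1,4,4,6-tetramethyl-2,3,3a,4,8,8a-hexahydroazulen-7(1H)-one
Conditions: MeTi(OiPr)3 (4 equiv), Et2O, 0 °C → rt, 24 h; sat. aq. NH4Cl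
Reagents that add atoms: methyltitanium triisopropoxide C[Ti](OC(C)C)(OC(C)C)OC(C)C
Why: Carbonyl addition of a non-basic, sterically demanding titanium methyl reagent: the saturated cyclohexanone reacts while the conjugated, tetrasubstituted cycloheptenone does not, and attack is equatorial because the axial path is blocked by the syn-axial angular methyl group, which places the new OH axial (7S).

Step 14
Reactants: 21 (1R,3aR,8aR)-1-(tert-butyldimethylsilyloxy)-5-{2-[(3R,5aR,6R,7S,9aR)-3-(tert-butyldimethylsilyloxy)-7-hydroxy-2,2,5a,7-tetramethyldecahydro-1-benzoxepin-6-yl]ethyl}-1,4,4,6-tetramethyl-2,3,3a,4,8,8a-hexahydroazulen-7(1H)-one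
Product: 22 (1R,3aR,8aR)-5-{2-[(3R,5aR,6R,7S,9aR)-3,7-dihydroxy-2,2,5a,7-tetramethyldecahydro-1-benzoxepin-6-yl]ethyl}-1-hydroxy-1,4,4,6-tetramethyl-2,3,3a,4,8,8a-hexahydroazulen-7(1H)-one
Conditions: HF·pyridine, THF, 0 → 40 °C
Reagents that add atoms: none
Why: Fluoride-driven cleavage of the secondary and tertiary silyl ethers (strong Si–F bond) frees the two alcohols without touching the enone or any stereocentre.

**Compound list**

1 | cyclopentane-1,3-dione | O=C1CCC(=O)C1 | starting material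
2 | ethyl glyoxylate | CCOC(=O)C=O | starting material
3 | ethyl 2-(2,5-dioxocyclopentylidene)acetate | CCOC(=O)C=C1C(=O)CCC1=O | intermediate (not isolated)
4 | ethyl 2-(2,5-dioxocyclopentyl)acetate | CCOC(=O)CC1C(=O)CCC1=O | intermediate
5 | ethyl 2-(2-chloro-5-oxocyclopent-1-en-1-yl)acetate | CCOC(=O)CC1=C(Cl)CCC1=O | intermediate
6 | pentan-3-one | CCC(=O)CC | starting material
7 | ethyl 2-[5-oxo-2-(3-oxopentan-2-yl)cyclopent-1-en-1-yl]acetate (racemic) | CCOC(=O)CC1=C(C(C)C(=O)CC)CCC1=O | intermediate (not isolated)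
8 | ethyl 2-[2-(2-methyl-3-oxopentan-2-yl)-5-oxocyclopent-1-en-1-yl]acetate | CCOC(=O)CC1=C(C(C)(C)C(=O)CC)CCC1=O | intermediate
9 | ethyl 2-[(5R)-5-hydroxy-5-methyl-2-(2-methyl-3-oxopentan-2-yl)cyclopent-1-en-1-yl]acetate | CCOC(=O)CC1=C(C(C)(C)C(=O)CC)CC[C@@]1(C)O | intermediate
10 | ethyl 2-[(1R,2R,5R)-2-hydroxy-2-methyl-5-(2-methyl-3-oxopentan-2-yl)cyclopentyl]acetate | CCC(=O)C(C)(C)[C@@H]1CC[C@@](C)(O)[C@@H]1CC(=O)OCC | intermediate
11 | (1R,3aR,8aR)-1-hydroxy-1,4,4,6-tetramethyloctahydroazulene-5,7(1H,6H)-dione (C6 epimers and enol) | CC1C(=O)C(C)(C)[C@@H]2CC[C@@](C)(O)[C@@H]2CC1=O | intermediate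
12 | (1R,3aR,8aR)-1,7-bis(tert-butyldimethylsilyloxy)-1,4,4,6-tetramethyl-2,3,3a,4,8,8a-hexahydroazulen-5(1H)-one | O=C1C(C)(C)[C@@H]2CC[C@@](C)(O[Si](C)(C)C(C)(C)C)[C@@H]2CC(O[Si](C)(C)C(C)(C)C)=C1C | intermediate
13 | (1R,3aR,8aR)-1,7-bis(tert-butyldimethylsilyloxy)-1,4,4,6-tetramethyl-5-methylidene-1,2,3,3a,4,5,8,8a-octahydroazulene | C=C1C(C)(C)[C@@H]2CC[C@@](C)(O[Si](C)(C)C(C)(C)C)[C@@H]2CC(O[Si](C)(C)C(C)(C)C)=C1C | intermediate
14 | geranyl bromide, (2E)-1-bromo-3,7-dimethylocta-2,6-diene | CC(C)=CCC/C(C)=C/CBr | starting material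
15 | N-methoxy-N-methylacetamide | CC(=O)N(C)OC | starting material
16 | (4E)-N-methoxy-N,5,9-trimethyldeca-4,8-dienamide | CC(C)=CCC/C(C)=C/CCC(=O)N(C)OC | intermediate
17 | 3-[(2R,3R)-3-{2-[(2R)-3,3-dimethyloxiran-2-yl]ethyl}-3-methyloxiran-2-yl]-N-methoxy-N-methylpropanamide | CON(C)C(=O)CC[C@H]1O[C@]1(C)CC[C@H]1OC1(C)C | intermediate
18 | 5-[(2R,3R)-3-{2-[(2R)-3,3-dimethyloxiran-2-yl]ethyl}-3-methyloxiran-2-yl]pent-1-en-3-one | C=CC(=O)CC[C@H]1O[C@]1(C)CC[C@H]1OC1(C)C | intermediate
19 | (1R,3aR,8aR)-1-(tert-butyldimethylsilyloxy)-5-{4-(tert-butyldimethylsilyloxy)-6-[(2R,3R)-3-{2-[(2R)-3,3-dimethyloxiran-2-yl]ethyl}-3-methyloxiran-2-yl]hex-3-en-1-yl}-1,4,4,6-tetramethyl-2,3,3a,4,8,8a-hexahydroazulen-7(1H)-one (enol ether E/Z mixture) | CC1=C(CCC=C(O[Si](C)(C)C(C)(C)C)CC[C@H]2O[C@]2(C)CC[C@H]2OC2(C)C)C(C)(C)[C@@H]2CC[C@@](C)(O[Si](C)(C)C(C)(C)C)[C@@H]2CC1=O | intermediate (not isolated)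
20 | (1R,3aR,8aR)-1-(tert-butyldimethylsilyloxy)-5-{2-[(3R,5aR,6R,9aR)-3-(tert-butyldimethylsilyloxy)-2,2,5a-trimethyl-7-oxodecahydro-1-benzoxepin-6-yl]ethyl}-1,4,4,6-tetramethyl-2,3,3a,4,8,8a-hexahydroazulen-7(1H)-one | CC1=C(CC[C@@H]2[C@@]3(C)CC[C@@H](O[Si](C)(C)C(C)(C)C)C(C)(C)O[C@@H]3CCC2=O)C(C)(C)[C@@H]2CC[C@@](C)(O[Si](C)(C)C(C)(C)C)[C@@H]2CC1=O | intermediate
21 | (1R,3aR,8aR)-1-(tert-butyldimethylsilyloxy)-5-{2-[(3R,5aR,6R,7S,9aR)-3-(tert-butyldimethylsilyloxy)-7-hydroxy-2,2,5a,7-tetramethyldecahydro-1-benzoxepin-6-yl]ethyl}-1,4,4,6-tetramethyl-2,3,3a,4,8,8a-hexahydroazulen-7(1H)-one | CC1=C(CC[C@@H]2[C@@]3(C)CC[C@@H](O[Si](C)(C)C(C)(C)C)C(C)(C)O[C@@H]3CC[C@]2(C)O)C(C)(C)[C@@H]2CC[C@@](C)(O[Si](C)(C)C(C)(C)C)[C@@H]2CC1=O | intermediate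
22 | (1R,3aR,8aR)-5-{2-[(3R,5aR,6R,7S,9aR)-3,7-dihydroxy-2,2,5a,7-tetramethyldecahydro-1-benzoxepin-6-yl]ethyl}-1-hydroxy-1,4,4,6-tetramethyl-2,3,3a,4,8,8a-hexahydroazulen-7(1H)-one (CNP0397160.1) | CC1=C(CC[C@@H]2[C@@]3(C)CC[C@@H](O)C(C)(C)O[C@@H]3CC[C@]2(C)O)C(C)(C)[C@@H]2CC[C@@](C)(O)[C@@H]2CC1=O | target

**Step count**

Total step count: 14. Longest linear sequence: 11 steps (steps 1 to 8, then 12 to 14, from cyclopentane-1,3-dione).

**Steps most likely to fail, with fallbacks**

Risk 1, step 12. The silyl triflate may open the epoxides of 18 before the Michael union has made the enol silane; the ketone oxygen then traps the epoxonium and gives a cyclic enol ether instead of the carbocycle. The fallback separates the two events and moves the union to the end; it sets out from 17 and 12 and comes back to the route at 21, so it also avoids step 13.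
- Allylmagnesium bromide (THF, −20 °C) converts 17 into 6-[(2R,3R)-3-{2-[(2R)-3,3-dimethyloxiran-2-yl]ethyl}-3-methyloxiran-2-yl]hex-1-en-4-one F1.
- Its doubly activated CH2 is silylated regioselectively (LiN(iPr)2, TBSCl, THF, −78 °C) to tert-butyl({6-[(2R,3R)-3-{2-[(2R)-3,3-dimethyloxiran-2-yl]ethyl}-3-methyloxiran-2-yl]hexa-1,3-dien-4-yl}oxy)dimethylsilane F2.
- TBSOTf (0.3 equiv) with 2,6-di-tert-butyl-4-methylpyridine in CH2Cl2 at −78 °C then effects the intramolecular oxa-/carbacyclization alone and gives (3R,5aR,6R,9aR)-3-(tert-butyldimethylsilyloxy)-6-ethenyl-2,2,5a-trimethyloctahydro-1-benzoxepin-7(2H)-one F3.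
- MeLi/CeCl3 (THF, −78 °C, equatorial attack) gives (3R,5aR,6R,7S,9aR)-3-(tert-butyldimethylsilyloxy)-6-ethenyl-2,2,5a,7-tetramethyldecahydro-1-benzoxepin-7-ol F4.
- 9-BBN followed by I2/NaOMe gives (3R,5aR,6R,7S,9aR)-3-(tert-butyldimethylsilyloxy)-6-(2-iodoethyl)-2,2,5a,7-tetramethyldecahydro-1-benzoxepin-7-ol F5.
- t-BuLi (3.1 equiv, Et2O, −78 °C) makes the alkoxide and the alkyllithium; this adds to the hindered ketone of 12, and aqueous oxalic acid then hydrolyses the silyl enol ether and dehydrates (Stork–Danheiser transposition) to 21.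

Risk 2, step 5. The tetrasubstituted alkene of 9 carries a quaternary carbon and may resist hydrogenation even with the tertiary OH as director (the same detour covers a poor enantiomeric excess in step 4). The fallback sets b3 last and uses a secondary carbinol as the director; it sets out from 8 and comes back at 10.
- CBS reduction of the cyclopentenone carbonyl (BH3·SMe2, (S)-2-methyl-CBS-oxazaborolidine, THF, −20 °C) gives ethyl 2-[(5R)-5-hydroxy-2-(2-methyl-3-oxopentan-2-yl)cyclopent-1-en-1-yl]acetate F6.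
- Hydrogenation directed by the better-binding secondary OH (H2, [Ir(cod)(PCy3)(py)]PF6) gives ethyl 2-[(1R,2R,5R)-2-hydroxy-5-(2-methyl-3-oxopentan-2-yl)cyclopentyl]acetate F7.
- Dess–Martin periodinane gives ethyl 2-[(1R,2R)-2-(2-methyl-3-oxopentan-2-yl)-5-oxocyclopentyl]acetate F8.
- Non-basic methylenation of the cyclopentanone with Cp2TiMe2 (no epimerization) gives ethyl 2-[(1R,2R)-5-methylidene-2-(2-methyl-3-oxopentan-2-yl)cyclopentyl]acetate F9.
- Mukaiyama hydration (Mn(dpm)3, PhSiH3, O2, i-PrOH) traps the tertiary radical with O2 on the face away from both cis side chains and gives 10.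

Risk 3, step 13. The titanium reagent may be too slow on the α-branched cyclohexanone, or may also attack the enone. The fallback replaces methyl addition by methylene transfer and hydride opening; it sets out from 20 and comes back at 21.
- Dimethylsulfoxonium methylide (Me3S(O)I, NaH, DMSO) adds reversibly and equatorially to the saturated ketone only (the β-carbon of the enone is fully substituted) and gives the 7-spiro-oxirane of 20 with the oxirane oxygen axial and cis to the angular methyl group F10.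
- LiAlH4 opens the oxirane at its CH2 and reduces the enone carbonyl, giving the 7-hydroxy-7-methyl compound carrying an allylic alcohol in place of the cycloheptenone carbonyl F11.
- MnO2 (CH2Cl2) reoxidizes only the allylic alcohol and gives 21.

Further compounds
F1 | step 12 | 6-[(2R,3R)-3-{2-[(2R)-3,3-dimethyloxiran-2-yl]ethyl}-3-methyloxiran-2-yl]hex-1-en-4-one | C=CCC(=O)CC[C@H]1O[C@]1(C)CC[C@H]1OC1(C)C
F2 | step 12 | tert-butyl({6-[(2R,3R)-3-{2-[(2R)-3,3-dimethyloxiran-2-yl]ethyl}-3-methyloxiran-2-yl]hexa-1,3-dien-4-yl}oxy)dimethylsilane | C=CC=C(O[Si](C)(C)C(C)(C)C)CC[C@H]1O[C@]1(C)CC[C@H]1OC1(C)C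
F3 | step 12 | (3R,5aR,6R,9aR)-3-(tert-butyldimethylsilyloxy)-6-ethenyl-2,2,5a-trimethyloctahydro-1-benzoxepin-7(2H)-one | C=C[C@@H]1[C@@]2(C)CC[C@@H](O[Si](C)(C)C(C)(C)C)C(C)(C)O[C@@H]2CCC1=O
F4 | step 12 | (3R,5aR,6R,7S,9aR)-3-(tert-butyldimethylsilyloxy)-6-ethenyl-2,2,5a,7-tetramethyldecahydro-1-benzoxepin-7-ol | C=C[C@@H]1[C@@]2(C)CC[C@@H](O[Si](C)(C)C(C)(C)C)C(C)(C)O[C@@H]2CC[C@]1(C)O
F5 | step 12 | (3R,5aR,6R,7S,9aR)-3-(tert-butyldimethylsilyloxy)-6-(2-iodoethyl)-2,2,5a,7-tetramethyldecahydro-1-benzoxepin-7-ol | ICC[C@@H]1[C@@]2(C)CC[C@@H](O[Si](C)(C)C(C)(C)C)C(C)(C)O[C@@H]2CC[C@]1(C)O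
F6 | step 5 | ethyl 2-[(5R)-5-hydroxy-2-(2-methyl-3-oxopentan-2-yl)cyclopent-1-en-1-yl]acetate | CCOC(=O)CC1=C(C(C)(C)C(=O)CC)CC[C@H]1O
F7 | step 5 | ethyl 2-[(1R,2R,5R)-2-hydroxy-5-(2-methyl-3-oxopentan-2-yl)cyclopentyl]acetate | CCC(=O)C(C)(C)[C@@H]1CC[C@@H](O)[C@@H]1CC(=O)OCC
F8 | step 5 | ethyl 2-[(1R,2R)-2-(2-methyl-3-oxopentan-2-yl)-5-oxocyclopentyl]acetate | CCC(=O)C(C)(C)[C@@H]1CCC(=O)[C@@H]1CC(=O)OCC
F9 | step 5 | ethyl 2-[(1R,2R)-5-methylidene-2-(2-methyl-3-oxopentan-2-yl)cyclopentyl]acetate | CCC(=O)C(C)(C)[C@@H]1CCC(=C)[C@@H]1CC(=O)OCC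
F10 | step 13 | 7-spiro-oxirane of 20 with the oxirane oxygen axial and cis to the angular methyl group | CC1=C(CC[C@@H]2[C@@]3(C)CC[C@@H](O[Si](C)(C)C(C)(C)C)C(C)(C)O[C@@H]3CC[C@@]24CO4)C(C)(C)[C@@H]2CC[C@@](C)(O[Si](C)(C)C(C)(C)C)[C@@H]2CC1=O
F11 | step 13 | 7-hydroxy-7-methyl compound carrying an allylic alcohol in place of the cycloheptenone carbonyl | CC1=C(CC[C@@H]2[C@@]3(C)CC[C@@H](O[Si](C)(C)C(C)(C)C)C(C)(C)O[C@@H]3CC[C@]2(C)O)C(C)(C)[C@@H]2CC[C@@](C)(O[Si](C)(C)C(C)(C)C)[C@@H]2CC1O
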